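1. At 6.00 d the birch run, which is this very flask followed so far, reads 26.3% target and 0.2% substrate, so 73.5% of the charge is a leftover that no reading shows.

| flask | substrate | first nucleophile | second nucleophile | temperature | remark | time |
|---|---|---|---|---|---|---|
| birch | 0.050 M | 0.060 M | 0.10 M | 80 °C | the very flask that is asked about, followed so far |  |
| ash | 0.050 M | 0.12 M | 0.10 M | 75 °C | run made earlier |  |
| flask | 0.050 M | 0.0600 M | 0.100 M | 80 °C |  | 8.0 d |

- birch (time / d: target / %, substrate / %): 0.833: 23.8, 17.6; 1.67: 26.0, 1.9; 3.00: 26.7, 0; 4.00: 26.5, 0.1; 5.00: 26.3, 0.3; 6.00: 26.3, 0.2
- ash (time / h: target / %, substrate / %): 6.00: 12.9, 74.2; 15.0: 18.9, 48.2; 20.0: 20.1, 39.3; 30.0: 23.8, 22.7; 40.0: 24.4, 14.2; 50.0: 23.3, 8.6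

(each reading ± 0.5 percentage points)

- north-east: at 8.0 d add second nucleophile, 100% of the amount charged, then wait 2.5 d
- south-west: at 8.0 d raise the temperature by 25 K, then wait 2.5 d
- north-west: change nothing and wait 2.5 d more
- east: at 8.0 d take out 90% of the target then present, then wait 2.5 d

- removed target is counted in
- additions bring no volume worth counting

- target, in percent of the substrate first charged, at 8.0 d
- which option adds most target ("none" when 2 percentage points or less is all one gets) (north-east / south-west / north-west / east / none)
- target present, with what was taken out counted in, in percent of the substrate first charged, after north-west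
- target present, with what was taken out counted in, in percent of the substrate first charged, after east

2. I divide the rate of target gain by the rate of substrate loss, so that time and the substrate's own slowing drop out, and I call this the gain (instantaneous yield). Up to 6.00 h the ash run reads a gain of 0.500.

3. Between 20.0 h and 50.0 h the ash gain reads 0.104, so it has slowed by a factor 0.208.

4. If each substrate took one first nucleophile and the gain followed c(first nucleophile) in proportion, that slowing would be a factor 0.583 at worst. The gain has fallen further than that, so I read the remaining factor 0.357 as target being lost again.

5. Yet birch target moves by 0.4 percentage points from 3.00 d to 6.00 d, less than the scatter. A loss that stops with target present looks to me like a balance with an unseen partner.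

6. The keep share, target over target plus partner, has the ceiling 0.526, taking the pool as at least the starting gain. Its floor is 0.264, taking the leftover as partner.

7. If a share of target is removed and the pool splits again, the gain in points is that share times the target times one minus the keep share. For east I reckon 11 points to 17 points, more than the margin. So I commit to east, the one option I have reckoned.

8. The forecast differs: 26.4% now, 26.3% after north-west, 26.4% after east, best none, on the ground “With no feedstock left, target looks like a dead end”.

9. The flask gives 26.3% now, 26.3% after north-west and 41.7% after east. Best is south-west, adding 23 points against 15 points for east.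

    substrate → intermediate (k = 2.48 × 10⁻⁵ s⁻¹, Ea = 123 kJ mol⁻¹)
    first nucleophile + intermediate → target (k = 0.448 M⁻¹ s⁻¹, Ea = 54.0 kJ mol⁻¹)
    second nucleophile + intermediate → other capture product (k = 0.0438 M⁻¹ s⁻¹, Ea = 48.0 kJ mol⁻¹)
    intermediate → solvolysis product (k = 0.00113 s⁻¹, Ea = 93.0 kJ mol⁻¹)
    intermediate → side product (k = 1.84 × 10⁻⁶ s⁻¹, Ea = 123 kJ mol⁻¹)
    target ⇌ isomer of the product (K = 1.90, k = 1.11 × 10⁻⁴ s⁻¹, Ea = 114 kJ mol⁻¹, ΔH = −56.0 kJ mol⁻¹)
    (constants at 80 °C)

10. At 8.00 d the flask holds 26.3% target and 49.9% isomer of the product, a keep share of 0.345, below my ceiling 0.526. Put into the rule, it gives 15 points for east. The neighbour flask, charged with 0.036 M of first nucleophile, holds 39.0% isomer of the product at 8.00 d. The flask's keep share turns that isomer into 20.5% target, and the neighbour flask holds 20.5%.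

Readings and results are calculated with constants of no real substance, and the scatter is random.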